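## Retrosynthetic overview

- The C11–O aryl ether is cut last (Mitsunobu coupling with umbelliferone). The C6 acetate and the C3 ketone, carried as a dioxolane, are finished after it.
- The 6α-oxygen and the C7=C8 alkene are traced to SmI2 opening of a 6α,7α-epoxy-8-en-11-oate. This comes from a drima-6,8-dien-11-oate, made by dehydrogenating the Diels–Alder adduct (alkene C6=C7) across C8–C9.
- Rings A and B are formed together. Cutting C5–C10 and C8–C9 gives a (2E,8E,10E)-trienoyl (S)-oxazolidinone, built linearly from methyl geranate, 3-chloro-3-methylbut-1-yne and (E)-1-bromopropene.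
- Feature on which this rests: in the trans-decalin, the fusion bond C5–C10 and the ring B bond C8–C9 flank the four-carbon bridge C1–C2–C3–C4 (C3 ketone, C4 gem-dimethyl). A C9=C10 enoyl unit (C10 methyl, C11 carbonyl) and a C5=C6–C7=C8 diene attached to C4 therefore fold into both rings in one cycloaddition.

Key step: step 9

Remark: ring carbons carry drimane numbers (C3 ketone, C4 gem-dimethyl, C5/C10 fusion, C6 oxygen, C8 methyl, C9–C11 side arm); β is the face of the C10 methyl and α the face of H5. The centres created in steps 1 and 3 are racemic and are destroyed in steps 2 and 4. Commercial (E)-1-bromoprop-1-ene is taken as the pure (E) isomer.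

## Route

Step 1
Reactants: 1 methyl (E)-geranate
Product: 2 methyl (E)-6,7-epoxy-3,7-dimethyloct-2-enoate (racemic)
Conditions: mCPBA, CH2Cl2, 0 °C
Reagents that add atoms: 3-chloroperbenzoic acid, OOC(=O)c1cccc(Cl)c1
Why: Prilezhaev epoxidation, in which the electron-rich trisubstituted 6,7-alkene should react far faster than the conjugated enoate alkene; the new centre is racemic and is removed in step 2.

Step 2
Reactants: 2 methyl (E)-6,7-epoxy-3,7-dimethyloct-2-enoate
Product: 3 methyl (E)-3-methyl-6-oxohex-2-enoate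
Conditions: H5IO6, THF/Et2O, 0 °C to rt
Reagents that add atoms: none
Why: Acid-mediated hydration of the epoxide at its tertiary carbon followed by Malaprade glycol cleavage should give the aldehyde and acetone, the aldehyde oxygen being the former epoxide oxygen; the enoate is inert.

Step 3
Reactants: 3 methyl (E)-3-methyl-6-oxohex-2-enoate; 4 3-chloro-3-methylbut-1-yne
Product: 6 methyl (2E)-6-hydroxy-3,7,7-trimethylnon-2-en-8-ynoate (racemic carbinol), via allenylzinc chloride 5 (not isolated)
Conditions: Zn dust (activated with BrCH2CH2Br, TMSCl), THF, 0 °C to rt; sat. aq. NH4Cl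
Reagents that add atoms: none
Why: Barbier propargylation, in which zinc insertion into the tertiary propargylic chloride gives the allenylzinc species, which should add to the aldehyde through a cyclic SE2' transition state at its dimethyl-substituted carbon and so place the quaternary C4 next to the carbinol; the enoate is not attacked by the organozinc, and the racemic carbinol centre is removed in step 4.

Step 4
Reactants: 6 methyl (2E)-6-hydroxy-3,7,7-trimethylnon-2-en-8-ynoate
Product: 7 methyl (2E)-3,7,7-trimethyl-6-oxonon-2-en-8-ynoate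
Conditions: Dess–Martin periodinane, NaHCO3, CH2Cl2, rt
Reagents that add atoms: none
Why: Dess–Martin oxidation of the secondary carbinol to the C3 ketone under buffered, non-enolising conditions; the quaternary α-carbon rules out alkyne-to-allene isomerisation.

Step 5
Reactants: 7 methyl (2E)-3,7,7-trimethyl-6-oxonon-2-en-8-ynoate
Product: 8 methyl (2E,8E)-3,7,7-trimethyl-6-oxo-9-(tributylstannyl)nona-2,8-dienoate
Conditions: Bu3SnH, PdCl2(PPh3)2 (cat.), THF, 0 °C
Reagents that add atoms: tributyltin hydride, CCCC[SnH](CCCC)CCCC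
Why: Palladium-catalysed syn hydrostannation of the terminal alkyne, in which the quaternary propargylic carbon should direct tin to the terminal carbon and give the (E)-vinylstannane; the trisubstituted enoate and the ketone react much more slowly.

Step 6
Reactants: 8 methyl (2E,8E)-3,7,7-trimethyl-6-oxo-9-(tributylstannyl)nona-2,8-dienoate; 9 (E)-1-bromoprop-1-ene
Product: 10 methyl (2E,8E,10E)-3,7,7-trimethyl-6-oxododeca-2,8,10-trienoate
Conditions: Pd(PPh3)4 (cat.), CuI, CsF, DMF, 45 °C
Reagents that add atoms: none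
Why: Stille coupling of a vinylstannane with a vinyl bromide proceeds with retention at both alkenes and should give the (E,E)-diene; ketone and ester are tolerated.

Step 7
Reactants: 10 methyl (2E,8E,10E)-3,7,7-trimethyl-6-oxododeca-2,8,10-trienoate
Product: 11 (2E,8E,10E)-3,7,7-trimethyl-6-oxododeca-2,8,10-trienoic acid
Conditions: LiOH·H2O, THF/MeOH/H2O, rt; then 1 M HCl to pH 3
Reagents that add atoms: lithium hydroxide, [Li+].[OH-]
Why: Saponification of the methyl ester; the ketone has a quaternary α-carbon on the diene side, so the diene cannot move into conjugation.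

Step 8
Reactants: 11 (2E,8E,10E)-3,7,7-trimethyl-6-oxododeca-2,8,10-trienoic acid; 12 (S)-4-benzyl-2-oxazolidinone
Product: 14 (S)-4-benzyl-3-[(2E,8E,10E)-3,7,7-trimethyl-6-oxododeca-2,8,10-trienoyl]oxazolidin-2-one, via pivalic mixed anhydride 13 (not isolated)
Conditions: PivCl, Et3N, THF, −20 °C; then 12, LiCl, −20 °C to rt
Reagents that add atoms: none
Why: N-acylation of the oxazolidinone through the mixed pivalic anhydride, which is attacked at the less hindered enoyl carbonyl; the mild LiCl/Et3N variant avoids strong base and should leave the enoate geometry intact.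

Step 9
Reactants: 14 (S)-4-benzyl-3-[(2E,8E,10E)-3,7,7-trimethyl-6-oxododeca-2,8,10-trienoyl]oxazolidin-2-one
Product: 15 (S)-4-benzyl-3-[(5α-H,8β-methyl,9β,10β-methyl)-3-oxodrim-6-en-11-oyl]oxazolidin-2-one (trans-fused octalin, alkene C6=C7)
Conditions: Me2AlCl (3 equiv), CH2Cl2, −30 °C to rt; then 1 M HCl
Reagents that add atoms: none
Why: Me2AlCl converts the imide into a cationic aluminium chelate of its two carbonyl groups (the excess is bound by the C3 ketone), which holds the enoyl unit s-cis and lowers its LUMO, and the tethered (E,E)-diene then adds in a concerted but asynchronous [4+2] cycloaddition that forms C8–C9 and C5–C10. The closest known reaction type is the Me2AlCl-promoted intramolecular Diels–Alder reaction of (E,E,E)-2,8,10-trienoyl oxazolidinones to trans-fused octalins, here with a β-methyl on the dienophile and a gem-dimethyl carbon next to the diene. Ring B (C5, C6, C7, C8 from the diene; C9, C10 from the dienophile) closes as the six-membered cycloaddition ring, and ring A closes in the same event in the fused (type 1) mode, its last bond C5–C10 joining the two ends of the chair-like tether C1–C2–C3–C4. The chelated acyl group sits endo and the tether exo, so H5 should come out trans to the C10 methyl; the (E)-enoyl geometry keeps C11 cis to the C10 methyl at C9, and the (E,E)-diene geometry puts the C8 methyl cis to C11. The benzyl group of the (S)-auxiliary covers the re face of C9 in the chelate, so the diene should add to the si face, which gives 10β-methyl and 5α-H. The step needs endo and π-facial selectivity, both secured by the rigid chelate, and a reactive folding of the tether, which the C4 gem-dimethyl group and the sp2 carbon C3 favour.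

Step 10
Reactants: 15 (S)-4-benzyl-3-[(5α-H,8β-methyl,9β,10β-methyl)-3-oxodrim-6-en-11-oyl]oxazolidin-2-one
Product: 17 (5α-H,8β-methyl,9α-H)-3-oxodrim-6-en-11-oic acid, via peroxy acid 16 (not isolated)
Conditions: LiOH, 30% H2O2, THF/H2O, 0 °C; then aq. Na2SO3; then 1 M HCl
Reagents that add atoms: hydrogen peroxide, OO
Why: Hydroperoxide cleavage of the N-acyl oxazolidinone, in which the small, α-effect nucleophile should attack the exocyclic carbonyl even of this hindered imide; sulfite reduces the peracid, the auxiliary is recovered, and ketone and alkene are untouched at 0 °C.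

Step 11
Reactants: 17 (5α-H,8β-methyl,9α-H)-3-oxodrim-6-en-11-oic acid
Product: 18 methyl (5α-H,8β-methyl,9α-H)-3-oxodrim-6-en-11-oate
Conditions: MeI, K2CO3, DMF, rt
Reagents that add atoms: iodomethane, CI
Why: O-alkylation (SN2) of the carboxylate, which does not depend on access to the hindered carbonyl carbon; the ketone is not C-alkylated with carbonate as base.

Step 12
Reactants: 18 methyl (5α-H,8β-methyl,9α-H)-3-oxodrim-6-en-11-oate
Product: 19 methyl (5α-H,8β-methyl,9α-H)-3,3-(ethylenedioxy)drim-6-en-11-oate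
Conditions: HOCH2CH2OH, p-TsOH·H2O (cat.), benzene, reflux (Dean–Stark)
Reagents that add atoms: ethylene glycol, OCCO
Why: Acid-catalysed ketalisation with azeotropic water removal, which protects the C3 ketone against the enolate, hydride and samarium steps that follow; the hindered ester and the isolated alkene are inert.

Step 13
Reactants: 19 methyl (5α-H,8β-methyl,9α-H)-3,3-(ethylenedioxy)drim-6-en-11-oate
Product: 21 methyl (5α-H,8β-methyl)-3,3-(ethylenedioxy)-9α-(phenylseleno)drim-6-en-11-oate, via lithium ester enolate 20 (not isolated)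
Conditions: LDA, THF/DMPU, −78 to 0 °C; then PhSeBr, −78 °C
Reagents that add atoms: phenylselenenyl bromide, Br[Se]c1ccccc1
Why: α-Selenenylation of the ester enolate, in which PhSeBr should approach C9 on the α face, away from the β-methyls on C10 and C8, so that selenium ends cis to H8 as the syn elimination requires.

Step 14
Reactants: 21 methyl (5α-H,8β-methyl)-3,3-(ethylenedioxy)-9α-(phenylseleno)drim-6-en-11-oate
Product: 23 methyl (5α-H)-3,3-(ethylenedioxy)drima-6,8-dien-11-oate, via selenoxide 22 (not isolated)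
Conditions: 30% H2O2, pyridine, CH2Cl2, 0 °C to rt
Reagents that add atoms: none
Why: Selenoxide syn elimination, for which the 9α-selenoxide has H8α as its only β-hydrogen, so the C8=C9 alkene should form and the stereocentres at C8 and C9 are erased on purpose; pyridine buffers the ketal.

Step 15
Reactants: 23 methyl (5α-H)-3,3-(ethylenedioxy)drima-6,8-dien-11-oate
Product: 24 methyl (5α-H)-6α,7α-epoxy-3,3-(ethylenedioxy)drim-8-en-11-oate
Conditions: mCPBA, NaHCO3, CH2Cl2, 0 °C
Reagents that add atoms: 3-chloroperbenzoic acid, OOC(=O)c1cccc(Cl)c1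
Why: Prilezhaev epoxidation, which should take the distal C6=C7 alkene in preference to the ester-bearing C8=C9 alkene, and from the α face, anti to the axial β-methyls on C10 and C4, setting C6 and C7.

Step 16
Reactants: 24 methyl (5α-H)-6α,7α-epoxy-3,3-(ethylenedioxy)drim-8-en-11-oate
Product: 26 methyl (5α-H,9α-H)-3,3-(ethylenedioxy)-6α-hydroxydrim-7-en-11-oate, via samarium dienolate 25 (not isolated)
Conditions: SmI2 (2.5 equiv), THF/MeOH, −90 °C
Reagents that add atoms: none
Why: Reductive opening of a γ,δ-epoxy-α,β-unsaturated ester, in which two single-electron transfers into the enoate expel the allylic C7–O bond while the C6–O bond and its configuration stay; methanol should protonate the dienolate kinetically at C9 on the α face, anti to the C10 methyl, leaving the ester arm equatorial and β and the alkene at C7=C8.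

Step 17
Reactants: 26 methyl (5α-H,9α-H)-3,3-(ethylenedioxy)-6α-hydroxydrim-7-en-11-oate
Product: 27 (5α-H,9α-H)-3,3-(ethylenedioxy)drim-7-ene-6α,11-diol
Conditions: LiAlH4, THF, 0 °C; then H2O
Reagents that add atoms: none
Why: Hydride reduction of the ester to the primary C11 alcohol; ketal, trisubstituted alkene and the C9 centre (non-basic work-up) are unaffected.

Step 18
Reactants: 27 (5α-H,9α-H)-3,3-(ethylenedioxy)drim-7-ene-6α,11-diol; 28 umbelliferone (7-hydroxycoumarin)
Product: 29 7-{[(5α-H,9α-H)-3,3-(ethylenedioxy)-6α-hydroxydrim-7-en-11-yl]oxy}-2H-chromen-2-one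
Conditions: PPh3, DIAD, THF, 0 °C to rt
Reagents that add atoms: none
Why: Mitsunobu etherification with the acidic coumarin phenol, in which the primary C11 hydroxyl should form the alkoxyphosphonium ion much faster than the secondary 6α-hydroxyl, which is crowded by the C4 gem-dimethyl group; no stereocentre is involved.

Step 19
Reactants: 29 7-{[(5α-H,9α-H)-3,3-(ethylenedioxy)-6α-hydroxydrim-7-en-11-yl]oxy}-2H-chromen-2-one
Product: 30 7-{[(5α-H,9α-H)-6α-acetoxy-3,3-(ethylenedioxy)drim-7-en-11-yl]oxy}-2H-chromen-2-one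
Conditions: Ac2O, DMAP (cat.), pyridine, CH2Cl2, rt
Reagents that add atoms: acetic anhydride, CC(=O)OC(C)=O
Why: DMAP-catalysed acylation of the equatorial secondary alcohol with retention at C6; the coumarin lactone and the ketal are stable to these conditions.

Step 20
Reactants: 30 7-{[(5α-H,9α-H)-6α-acetoxy-3,3-(ethylenedioxy)drim-7-en-11-yl]oxy}-2H-chromen-2-one
Product: 31 7-{[(5α-H,9α-H)-6α-acetoxy-3-oxodrim-7-en-11-yl]oxy}-2H-chromen-2-one (target CNP0140705.1)
Conditions: 80% aq. AcOH, THF, 45 °C
Reagents that add atoms: water, O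
Why: Mild acid hydrolysis of the dioxolane, which is strained by the neighbouring gem-dimethyl group, should free the C3 ketone without ionising the allylic acetate or opening the lactone; C5, with its quaternary neighbours, cannot epimerise.

## Compound list

1 | methyl (E)-geranate | COC(=O)/C=C(\C)CCC=C(C)C | starting material
2 | methyl (E)-6,7-epoxy-3,7-dimethyloct-2-enoate (racemic) | COC(=O)/C=C(\C)CCC1OC1(C)C | intermediate
3 | methyl (E)-3-methyl-6-oxohex-2-enoate | COC(=O)/C=C(\C)CCC=O | intermediate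
4 | 3-chloro-3-methylbut-1-yne | CC(C)(Cl)C#C | starting material
5 | (3-methylbuta-1,2-dien-1-yl)zinc chloride | CC(C)=C=C[Zn]Cl | intermediate
6 | methyl (2E)-6-hydroxy-3,7,7-trimethylnon-2-en-8-ynoate (racemic) | COC(=O)/C=C(\C)CCC(O)C(C)(C)C#C | intermediate
7 | methyl (2E)-3,7,7-trimethyl-6-oxonon-2-en-8-ynoate | COC(=O)/C=C(\C)CCC(=O)C(C)(C)C#C | intermediate
8 | methyl (2E,8E)-3,7,7-trimethyl-6-oxo-9-(tributylstannyl)nona-2,8-dienoate | COC(=O)/C=C(\C)CCC(=O)C(C)(C)/C=C/[Sn](CCCC)(CCCC)CCCC | intermediate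
9 | (E)-1-bromoprop-1-ene | C/C=C/Br | starting material
10 | methyl (2E,8E,10E)-3,7,7-trimethyl-6-oxododeca-2,8,10-trienoate | COC(=O)/C=C(\C)CCC(=O)C(C)(C)/C=C/C=C/C | intermediate
11 | (2E,8E,10E)-3,7,7-trimethyl-6-oxododeca-2,8,10-trienoic acid | OC(=O)/C=C(\C)CCC(=O)C(C)(C)/C=C/C=C/C | intermediate
12 | (S)-4-benzyl-2-oxazolidinone | O=C1OC[C@H](Cc2ccccc2)N1 | starting material
13 | pivalic (2E,8E,10E)-3,7,7-trimethyl-6-oxododeca-2,8,10-trienoic anhydride | CC(C)(C)C(=O)OC(=O)/C=C(\C)CCC(=O)C(C)(C)/C=C/C=C/C | intermediate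
14 | (S)-4-benzyl-3-[(2E,8E,10E)-3,7,7-trimethyl-6-oxododeca-2,8,10-trienoyl]oxazolidin-2-one | O=C1OC[C@H](Cc2ccccc2)N1C(=O)/C=C(\C)CCC(=O)C(C)(C)/C=C/C=C/C | intermediate
15 | (S)-4-benzyl-3-[(5α-H,8β-methyl,9β,10β-methyl)-3-oxodrim-6-en-11-oyl]oxazolidin-2-one | C1=C[C@H](C)[C@H](C(=O)N3C(=O)OC[C@@H]3Cc3ccccc3)[C@@]2(C)CCC(=O)C(C)(C)[C@H]12 | intermediate
16 | (5α-H,8β-methyl,9α-H)-3-oxodrim-6-ene-11-peroxoic acid | C1=C[C@H](C)[C@H](C(=O)OO)[C@@]2(C)CCC(=O)C(C)(C)[C@H]12 | intermediate
17 | (5α-H,8β-methyl,9α-H)-3-oxodrim-6-en-11-oic acid | C1=C[C@H](C)[C@H](C(=O)O)[C@@]2(C)CCC(=O)C(C)(C)[C@H]12 | intermediate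
18 | methyl (5α-H,8β-methyl,9α-H)-3-oxodrim-6-en-11-oate | C1=C[C@H](C)[C@H](C(=O)OC)[C@@]2(C)CCC(=O)C(C)(C)[C@H]12 | intermediate
19 | methyl (5α-H,8β-methyl,9α-H)-3,3-(ethylenedioxy)drim-6-en-11-oate | C1=C[C@H](C)[C@H](C(=O)OC)[C@@]2(C)CCC3(OCCO3)C(C)(C)[C@H]12 | intermediate
20 | lithium enolate of 19 (C9=C11) | C1=C[C@H](C)C(=C([O-])OC)[C@@]2(C)CCC3(OCCO3)C(C)(C)[C@H]12.[Li+] | intermediate
21 | methyl (5α-H,8β-methyl)-3,3-(ethylenedioxy)-9α-(phenylseleno)drim-6-en-11-oate | C1=C[C@H](C)[C@]([Se]c3ccccc3)(C(=O)OC)[C@@]2(C)CCC3(OCCO3)C(C)(C)[C@H]12 | intermediate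
22 | selenoxide of 21 | C1=C[C@H](C)[C@]([Se](=O)c3ccccc3)(C(=O)OC)[C@@]2(C)CCC3(OCCO3)C(C)(C)[C@H]12 | intermediate
23 | methyl (5α-H)-3,3-(ethylenedioxy)drima-6,8-dien-11-oate | C1=CC(C)=C(C(=O)OC)[C@@]2(C)CCC3(OCCO3)C(C)(C)[C@H]12 | intermediate
24 | methyl (5α-H)-6α,7α-epoxy-3,3-(ethylenedioxy)drim-8-en-11-oate | O1[C@H]2[C@@H]1C(C)=C(C(=O)OC)[C@@]3(C)CCC4(OCCO4)C(C)(C)[C@H]23 | intermediate
25 | samarium 6-alkoxide dienolate from 24 | [O-][C@H]1C=C(C)C(=C([O-])OC)[C@@]2(C)CCC3(OCCO3)C(C)(C)[C@H]12.[Sm+3].[Sm+3].[I-].[I-].[I-].[I-] | intermediate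
26 | methyl (5α-H,9α-H)-3,3-(ethylenedioxy)-6α-hydroxydrim-7-en-11-oate | O[C@H]1C=C(C)[C@H](C(=O)OC)[C@@]2(C)CCC3(OCCO3)C(C)(C)[C@H]12 | intermediate
27 | (5α-H,9α-H)-3,3-(ethylenedioxy)drim-7-ene-6α,11-diol | O[C@H]1C=C(C)[C@H](CO)[C@@]2(C)CCC3(OCCO3)C(C)(C)[C@H]12 | intermediate
28 | umbelliferone (7-hydroxycoumarin) | Oc1ccc2ccc(=O)oc2c1 | starting material
29 | 7-{[(5α-H,9α-H)-3,3-(ethylenedioxy)-6α-hydroxydrim-7-en-11-yl]oxy}-2H-chromen-2-one | O[C@H]1C=C(C)[C@H](COc2ccc3ccc(=O)oc3c2)[C@@]2(C)CCC3(OCCO3)C(C)(C)[C@H]12 | intermediate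
30 | 7-{[(5α-H,9α-H)-6α-acetoxy-3,3-(ethylenedioxy)drim-7-en-11-yl]oxy}-2H-chromen-2-one | CC(=O)O[C@H]1C=C(C)[C@H](COc2ccc3ccc(=O)oc3c2)[C@@]2(C)CCC3(OCCO3)C(C)(C)[C@H]12 | intermediate
31 | 7-{[(5α-H,9α-H)-6α-acetoxy-3-oxodrim-7-en-11-yl]oxy}-2H-chromen-2-one (CNP0140705.1) | CC(=O)O[C@H]1C=C(C)[C@H](COc2ccc3ccc(=O)oc3c2)[C@@]2(C)CCC(=O)C(C)(C)[C@H]12 | target

## Step count

Total steps: 20. Longest linear sequence: 20 steps (from methyl geranate 1 to target 31).

## Steps most likely to fail

**Step 9 (intramolecular Diels–Alder).**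
- What may go wrong: bond formation between the fully substituted enoyl β-carbon C10 and the diene terminus C5, which sits next to the quaternary C4, may be too slow. The β-methyl that lies cis to the chelated carbonyl may also twist the enoyl unit out of the chelate plane, so that facial control erodes or the diene polymerises under the Lewis acid.
- Fallback: it sets out from triene keto ester 10 and comes back at keto ester 18, and it replaces auxiliary control by control from a C3 carbinol centre. The C3 ketone of 10 would be reduced with (R)-2-methyl-CBS-oxazaborolidine and BH3·SMe2 to methyl (2E,6S,8E,10E)-6-hydroxy-3,7,7-trimethyldodeca-2,8,10-trienoate F1. This would be silylated (TBSOTf, 2,6-lutidine) to the tert-butyldimethylsilyl ether F2. F2 would be cyclised thermally (toluene, BHT, 170 °C, sealed tube), where the equatorial silyloxy group in the chair-like tether should select the diene face that gives 5α-H and 10β-methyl, to the 3β-silyloxy drim-6-en-11-oate F3. TBAF would give the 3β-hydroxy ester F4, and Dess–Martin oxidation would restore the ketone of 18.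

**Step 13 (selenenylation at C9).**
- What may go wrong: deprotonation of the α-C–H flanked by the quaternary C10 and the substituted C8 may be incomplete, or C–Se bond formation at the resulting fully substituted enolate carbon may be slow, so that starting ester returns.
- Fallback: it sets out from ketal ester 19 and comes back at dienoate 23, and it moves the dehydrogenation to the aldehyde oxidation level, where enolisation is much easier. LiAlH4 would reduce 19 to (5α-H,8β-methyl,9α-H)-3,3-(ethylenedioxy)drim-6-en-11-ol F5. Dess–Martin oxidation would give the corresponding drim-6-en-11-al F6. IBX in DMSO/toluene at 70 °C would dehydrogenate this to 3,3-(ethylenedioxy)drima-6,8-dien-11-al F7. Pinnick oxidation (NaClO2, NaH2PO4, 2-methyl-2-butene) would give 3,3-(ethylenedioxy)drima-6,8-dien-11-oic acid F8, and MeI/K2CO3 in DMF would give 23.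

**Step 18 (Mitsunobu etherification).**
- What may go wrong: displacement at the β-branched C11 carbon beside C9 and C10 may be sluggish, so that the allylic 6α-hydroxyl competes (etherification or elimination) and the hydrazide adduct accumulates.
- Fallback: it sets out from hydroxy ester 26 and comes back at coumarin ether 29. It masks the C6 hydroxyl and makes the C11 oxygen the nucleophile, so that no substitution at carbon C11 is needed. TBSOTf and 2,6-lutidine would give the 6α-silyloxy ester F9, and LiAlH4 would give the 6α-silyloxy drim-7-en-11-ol F10. Palladium-catalysed C–O coupling with commercial 7-bromocoumarin ([Pd(allyl)Cl]2, RockPhos, Cs2CO3, toluene, 90 °C) would give the 6α-silyloxy coumarin ether F11. TBAF in THF would then free the 6α-hydroxyl to give 29.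

## Further compounds

F1 | step 9 | methyl (2E,6S,8E,10E)-6-hydroxy-3,7,7-trimethyldodeca-2,8,10-trienoate | COC(=O)/C=C(\C)CC[C@H](O)C(C)(C)/C=C/C=C/C
F2 | step 9 | methyl (2E,6S,8E,10E)-6-(tert-butyldimethylsilyloxy)-3,7,7-trimethyldodeca-2,8,10-trienoate | COC(=O)/C=C(\C)CC[C@H](O[Si](C)(C)C(C)(C)C)C(C)(C)/C=C/C=C/C
F3 | step 9 | methyl (5α-H,8β-methyl,9α-H)-3β-(tert-butyldimethylsilyloxy)drim-6-en-11-oate | C1=C[C@H](C)[C@H](C(=O)OC)[C@@]2(C)CC[C@H](O[Si](C)(C)C(C)(C)C)C(C)(C)[C@H]12
F4 | step 9 | methyl (5α-H,8β-methyl,9α-H)-3β-hydroxydrim-6-en-11-oate | C1=C[C@H](C)[C@H](C(=O)OC)[C@@]2(C)CC[C@H](O)C(C)(C)[C@H]12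
F5 | step 13 | (5α-H,8β-methyl,9α-H)-3,3-(ethylenedioxy)drim-6-en-11-ol | C1=C[C@H](C)[C@H](CO)[C@@]2(C)CCC3(OCCO3)C(C)(C)[C@H]12
F6 | step 13 | (5α-H,8β-methyl,9α-H)-3,3-(ethylenedioxy)drim-6-en-11-al | C1=C[C@H](C)[C@H](C=O)[C@@]2(C)CCC3(OCCO3)C(C)(C)[C@H]12
F7 | step 13 | (5α-H)-3,3-(ethylenedioxy)drima-6,8-dien-11-al | C1=CC(C)=C(C=O)[C@@]2(C)CCC3(OCCO3)C(C)(C)[C@H]12
F8 | step 13 | (5α-H)-3,3-(ethylenedioxy)drima-6,8-dien-11-oic acid | C1=CC(C)=C(C(=O)O)[C@@]2(C)CCC3(OCCO3)C(C)(C)[C@H]12
F9 | step 18 | methyl (5α-H,9α-H)-6α-(tert-butyldimethylsilyloxy)-3,3-(ethylenedioxy)drim-7-en-11-oate | CC(C)(C)[Si](C)(C)O[C@H]1C=C(C)[C@H](C(=O)OC)[C@@]2(C)CCC3(OCCO3)C(C)(C)[C@H]12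
F10 | step 18 | (5α-H,9α-H)-6α-(tert-butyldimethylsilyloxy)-3,3-(ethylenedioxy)drim-7-en-11-ol | CC(C)(C)[Si](C)(C)O[C@H]1C=C(C)[C@H](CO)[C@@]2(C)CCC3(OCCO3)C(C)(C)[C@H]12
F11 | step 18 | 7-{[(5α-H,9α-H)-6α-(tert-butyldimethylsilyloxy)-3,3-(ethylenedioxy)drim-7-en-11-yl]oxy}-2H-chromen-2-one | CC(C)(C)[Si](C)(C)O[C@H]1C=C(C)[C@H](COc2ccc3ccc(=O)oc3c2)[C@@]2(C)CCC3(OCCO3)C(C)(C)[C@H]12
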